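**Strategy.** The only stereocentre is the quaternary benzylic carbon C2 of a terminal oxirane whose ring carbon C3 (a CH2) is bonded to nothing but C2 and the ring oxygen. This lets the three-membered ring be cut back to the C=O of an aryl acetoxymethyl ketone plus one methylene carbon from a sulfoxonium ylide. Under chiral LaLi3(binaphthoxide)3 the ylide adds to one ketone face and the betaine closes, so the C2–C3 bond, the C3–O bond, the oxirane and the stereocentre arise in one operation. The precursor already carries the acetate and the pentanoate; its phenol is a triisopropylsilyl ether, robust towards acetate, alkoxide and ylide, and is exchanged for the isobutyrate last.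

Key step: step 6

Assumption: the (S)-binaphthoxide catalyst is taken to deliver the methylene group to the ketone face that leads to the (S)-oxirane, by analogy with aryl methyl ketones (aryl as the large flank, CH2OAc as the small one); should the sense prove opposite, the (R)-binaphthoxide catalyst is used with nothing else changed.

**Step 1**
Reactants: 1 methyl 3-hydroxy-4-iodobenzoate; 2 triisopropylsilyl chloride
Product: 3 methyl 4-iodo-3-(triisopropylsilyloxy)benzoate
Conditions: TIPSCl (1.2 equiv), imidazole (2.5 equiv), DMF, rt to 40 °C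
Reagents that add atoms: triisopropylsilyl chloride (2), CC(C)[Si](Cl)(C(C)C)C(C)C
Why: Imidazole-promoted O-silylation of the only hydroxyl group present should give the aryl silyl ether, the ortho iodine slowing but not blocking the reaction and the methyl ester staying inert.

**Step 2**
Reactants: 3 methyl 4-iodo-3-(triisopropylsilyloxy)benzoate
Product: 4 [4-iodo-3-(triisopropylsilyloxy)phenyl]methanol
Conditions: iBu2AlH (2.5 equiv), CH2Cl2, −78 to 0 °C; aqueous potassium sodium tartrate
Reagents that add atoms: none
Why: Hydride reduction of the methyl ester by diisobutylaluminium hydride should stop cleanly at the benzylic alcohol, since the aryl iodide and the hindered aryl silyl ether do not react at low temperature.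

**Step 3**
Reactants: 4 [4-iodo-3-(triisopropylsilyloxy)phenyl]methanol; 5 pentanoyl chloride
Product: 6 [4-iodo-3-(triisopropylsilyloxy)phenyl]methyl pentanoate
Conditions: pentanoyl chloride (1.2 equiv), pyridine (2 equiv), DMAP (5 mol %), CH2Cl2, 0 °C to rt
Reagents that add atoms: pentanoyl chloride (5), CCCCC(Cl)=O
Why: Esterification of the single free hydroxyl group with an acid chloride under nucleophilic catalysis is standard and leaves the silyl ether and the iodide alone.

**Step 4**
Reactants: 6 [4-iodo-3-(triisopropylsilyloxy)phenyl]methyl pentanoate; 7 tributyl(1-ethoxyvinyl)stannane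
Product: 9 [4-(2-bromoacetyl)-3-(triisopropylsilyloxy)phenyl]methyl pentanoate, via aryl 1-ethoxyvinyl ether 8 (not isolated)
Conditions: 7 (1.1 equiv), Pd(PPh3)4 (5 mol %), toluene, 100 °C; then 0 °C, THF/H2O (3:1), NBS (1.2 equiv)
Reagents that add atoms: tributyl(1-ethoxyvinyl)stannane (7), CCCC[Sn](CCCC)(CCCC)C(=C)OCC; N-bromosuccinimide, O=C1CCC(=O)N1Br; water, O
Why: Stille coupling at the aryl iodide under zerovalent palladium installs the 1-ethoxyvinyl group, and bromination of this electron-rich enol ether by NBS in wet THF gives a bromo-oxocarbenium ion that water converts to the bromomethyl ketone with loss of ethanol, so no acid is formed and the arene, the silyl ether and the ester are spared.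

**Step 5**
Reactants: 9 [4-(2-bromoacetyl)-3-(triisopropylsilyloxy)phenyl]methyl pentanoate; 10 potassium acetate
Product: 11 [4-(2-acetoxyacetyl)-3-(triisopropylsilyloxy)phenyl]methyl pentanoate
Conditions: KOAc (1.5 equiv, dried), 18-crown-6 (10 mol %), MeCN, rt
Reagents that add atoms: potassium acetate (10), CC(=O)[O-].[K+]
Why: SN2 displacement of the activated alpha-keto bromide by acetate is the standard phenacyl ester synthesis, run dry so that the hindered aryl silyl ether and the pentanoate are not attacked.

**Step 6**
Reactants: 11 [4-(2-acetoxyacetyl)-3-(triisopropylsilyloxy)phenyl]methyl pentanoate; 12 trimethylsulfoxonium iodide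
Product: 15 [4-[(2S)-2-(acetoxymethyl)oxiran-2-yl]-3-(triisopropylsilyloxy)phenyl]methyl pentanoate, via dimethylsulfoxonium methylide 13 (not isolated), via sulfoxonium alkoxide betaine 14 (not isolated)
Conditions: 12, NaH, THF, reflux, filtered under argon; then 11, (S)-LaLi3(binaphthoxide)3 (10 mol %), (2,4,6-(MeO)3C6H2)3P=O (10 mol %), 5 Å MS, THF, 0 °C to rt, 13 (1.2 equiv) added slowly
Reagents that add atoms: trimethylsulfoxonium iodide (12), C[S+](C)(C)=O.[I-]
Why: The trivalent lanthanum centre of the heterobimetallic catalyst binds the ketone oxygen as a Lewis acid while a lithium binaphthoxide holds the ylide, so the ylide carbon adds to one face of the C=O to give betaine 14, whose alkoxide then displaces dimethyl sulfoxide from the neighbouring CH2 to make the C–O bond. The closest known reaction is the LaLi3(binaphthoxide)3/phosphine oxide-catalysed asymmetric Corey–Chaykovsky epoxidation of aryl methyl ketones, applied here to an aryl ketone whose small flank is CH2OAc in place of CH3. The oxirane closes in a 3-exo-tet mode by intramolecular SN2 at the sulfoxonium-bearing carbon. The quaternary stereocentre is set under catalyst control by the (S)-binaphthoxide framework, which distinguishes the bulky ortho-silyloxyaryl flank from the slim CH2OAc flank, and it is not touched by the closure, which takes place at the adjacent CH2 (the descriptor changes from R in 14 to S in 15 only through the priority rules). The step needs enantiofacial selectivity together with chemoselectivity for ketone addition over ester acylation and over enolisation: the alpha-acetoxy group raises the electrophilicity of the carbonyl, the two alkyl esters are far poorer acceptors for the stabilised ylide, slow addition keeps the basic ylide scarce, and the triisopropylsilyl group is too hindered to migrate from the phenol oxygen to the betaine alkoxide.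

**Step 7**
Reactants: 15 [4-[(2S)-2-(acetoxymethyl)oxiran-2-yl]-3-(triisopropylsilyloxy)phenyl]methyl pentanoate; 16 isobutyric anhydride
Product: 18 [4-[(2S)-2-(acetoxymethyl)oxiran-2-yl]-3-(2-methylpropanoyloxy)phenyl]methyl pentanoate, via caesium phenoxide 17 (not isolated)
Conditions: (iPrCO)2O (3 equiv), CsF (2 equiv), DMF, 0 °C to rt
Reagents that add atoms: isobutyric anhydride (16), CC(C)C(=O)OC(=O)C(C)C
Why: Fluoride attacks silicon and releases phenoxide 17 in the presence of excess anhydride, which acylates it at once (one-pot desilylative acylation of an aryl silyl ether), so the phenoxide should not build up beside the oxirane and the acetate, and the stereocentre is not involved.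

**Compound list**
1 | methyl 3-hydroxy-4-iodobenzoate | COC(=O)c1ccc(I)c(O)c1 | starting material
2 | triisopropylsilyl chloride | CC(C)[Si](Cl)(C(C)C)C(C)C | starting material
3 | methyl 4-iodo-3-(triisopropylsilyloxy)benzoate | COC(=O)c1ccc(I)c(O[Si](C(C)C)(C(C)C)C(C)C)c1 | intermediate
4 | [4-iodo-3-(triisopropylsilyloxy)phenyl]methanol | OCc1ccc(I)c(O[Si](C(C)C)(C(C)C)C(C)C)c1 | intermediate
5 | pentanoyl chloride | CCCCC(Cl)=O | starting material
6 | [4-iodo-3-(triisopropylsilyloxy)phenyl]methyl pentanoate | CCCCC(=O)OCc1ccc(I)c(O[Si](C(C)C)(C(C)C)C(C)C)c1 | intermediate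
7 | tributyl(1-ethoxyvinyl)stannane | CCCC[Sn](CCCC)(CCCC)C(=C)OCC | starting material
8 | [4-(1-ethoxyethenyl)-3-(triisopropylsilyloxy)phenyl]methyl pentanoate (not isolated) | CCCCC(=O)OCc1ccc(C(=C)OCC)c(O[Si](C(C)C)(C(C)C)C(C)C)c1 | intermediate
9 | [4-(2-bromoacetyl)-3-(triisopropylsilyloxy)phenyl]methyl pentanoate | CCCCC(=O)OCc1ccc(C(=O)CBr)c(O[Si](C(C)C)(C(C)C)C(C)C)c1 | intermediate
10 | potassium acetate | CC(=O)[O-].[K+] | starting material
11 | [4-(2-acetoxyacetyl)-3-(triisopropylsilyloxy)phenyl]methyl pentanoate, i.e. 2-acetoxy-1-[4-(pentanoyloxymethyl)-2-(triisopropylsilyloxy)phenyl]ethanone | CCCCC(=O)OCc1ccc(C(=O)COC(C)=O)c(O[Si](C(C)C)(C(C)C)C(C)C)c1 | intermediate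
12 | trimethylsulfoxonium iodide | C[S+](C)(C)=O.[I-] | starting material
13 | dimethylsulfoxonium methylide (not isolated) | [CH2-][S+](C)(C)=O | intermediate
14 | [4-[(2R)-1-acetoxy-3-(dimethyloxosulfonio)-2-oxidopropan-2-yl]-3-(triisopropylsilyloxy)phenyl]methyl pentanoate, zwitterionic betaine (not isolated) | CCCCC(=O)OCc1ccc([C@@]([O-])(COC(C)=O)C[S+](C)(C)=O)c(O[Si](C(C)C)(C(C)C)C(C)C)c1 | intermediate
15 | [4-[(2S)-2-(acetoxymethyl)oxiran-2-yl]-3-(triisopropylsilyloxy)phenyl]methyl pentanoate | CCCCC(=O)OCc1ccc([C@@]2(COC(C)=O)CO2)c(O[Si](C(C)C)(C(C)C)C(C)C)c1 | intermediate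
16 | isobutyric anhydride | CC(C)C(=O)OC(=O)C(C)C | starting material
17 | caesium 2-[(2S)-2-(acetoxymethyl)oxiran-2-yl]-5-(pentanoyloxymethyl)phenolate (not isolated) | CCCCC(=O)OCc1ccc([C@@]2(COC(C)=O)CO2)c([O-])c1.[Cs+] | intermediate
18 | [4-[(2S)-2-(acetoxymethyl)oxiran-2-yl]-3-(2-methylpropanoyloxy)phenyl]methyl pentanoate (CNP0107520.1) | CCCCC(=O)OCc1ccc([C@@]2(COC(C)=O)CO2)c(OC(=O)C(C)C)c1 | target

**Totals**
Total step count: 7
Longest linear sequence: 7 steps (1 to 18)

**Steps most likely to fail**

Step 6. The basic ylide may enolise the acetoxymethyl ketone instead of adding to it. The acetyl group may shift onto the betaine alkoxide before ring closure. The ortho-substituted aryl flank may also be read poorly by the catalyst, giving low facial selectivity. The fallback avoids ylide chemistry and sets out from aryl iodide 6. Propargyl alcohol is hydrostannylated (Bu3SnH, Mo(CO)3(CNtBu)3 cat., THF, 55 °C) to the internal vinylstannane 2-(tributylstannyl)prop-2-en-1-ol F1. Stille coupling of 6 with F1 (Pd(PPh3)4, CuI, DMF, 60 °C) should give the 2-aryl allylic alcohol [4-(3-hydroxyprop-1-en-2-yl)-3-(triisopropylsilyloxy)phenyl]methyl pentanoate F2. Sharpless asymmetric epoxidation (Ti(OiPr)4, D-(−)-diethyl tartrate, tBuOOH, 4 Å MS, CH2Cl2, −20 °C) should then give the epoxy alcohol [4-[(2R)-2-(hydroxymethyl)oxiran-2-yl]-3-(triisopropylsilyloxy)phenyl]methyl pentanoate F3. The D-tartrate is the one that delivers oxygen to the face required here. Acetylation (Ac2O, pyridine, 0 °C) comes back to the route at 15; the descriptor changes from R to S only because CH2OAc outranks the ring CH2.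

Step 5. Acetate may strip the silyl group from the ortho-acyl aryl ether, after which the phenoxide would close onto the bromomethyl ketone; the substitution may also stall on the hindered substrate. The fallback avoids the halo ketone and sets out from enol ether 8, which is isolated this time (step 4 stopped before the NBS addition, filtration through Et3N-deactivated silica). Catalytic dihydroxylation (OsO4 2 mol %, N-methylmorpholine N-oxide, acetone/H2O, 0 °C) gives a hemiketal that loses ethanol to the hydroxy ketone [4-(2-hydroxyacetyl)-3-(triisopropylsilyloxy)phenyl]methyl pentanoate F4. Acetylation (Ac2O, pyridine, DMAP cat., CH2Cl2, 0 °C) comes back to the route at 11.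

Step 7. The phenoxide set free by fluoride may take over the neighbouring acetyl group or open the benzylic oxirane before it is acylated, and fluoride or carboxylate may open the oxirane on their own. The fallback puts the aryl isobutyrate in place before any oxirane exists and builds the oxirane with an oxidant that tolerates aryl esters. It sets out from 6. Desilylative acylation (CsF, (iPrCO)2O, DMF, rt) on this robust substrate gives [4-iodo-3-(2-methylpropanoyloxy)phenyl]methyl pentanoate F5. Stille coupling with the stannane 2-(tributylstannyl)prop-2-en-1-ol F1, made as above (Pd(PPh3)4, CuI, DMF, 60 °C), gives [4-(3-hydroxyprop-1-en-2-yl)-3-(2-methylpropanoyloxy)phenyl]methyl pentanoate F6. Sharpless asymmetric epoxidation with D-(−)-diethyl tartrate (Ti(OiPr)4, tBuOOH, 4 Å MS, CH2Cl2, −20 °C) gives [4-[(2R)-2-(hydroxymethyl)oxiran-2-yl]-3-(2-methylpropanoyloxy)phenyl]methyl pentanoate F7. Acetylation (Ac2O, pyridine, 0 °C) comes back to the route at 18.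

**Further compounds**
F1 | step 6 | 2-(tributylstannyl)prop-2-en-1-ol | OCC(=C)[Sn](CCCC)(CCCC)CCCC
F2 | step 6 | [4-(3-hydroxyprop-1-en-2-yl)-3-(triisopropylsilyloxy)phenyl]methyl pentanoate | CCCCC(=O)OCc1ccc(C(=C)CO)c(O[Si](C(C)C)(C(C)C)C(C)C)c1
F3 | step 6 | [4-[(2R)-2-(hydroxymethyl)oxiran-2-yl]-3-(triisopropylsilyloxy)phenyl]methyl pentanoate | CCCCC(=O)OCc1ccc([C@@]2(CO)CO2)c(O[Si](C(C)C)(C(C)C)C(C)C)c1
F4 | step 5 | [4-(2-hydroxyacetyl)-3-(triisopropylsilyloxy)phenyl]methyl pentanoate | CCCCC(=O)OCc1ccc(C(=O)CO)c(O[Si](C(C)C)(C(C)C)C(C)C)c1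
F5 | step 7 | [4-iodo-3-(2-methylpropanoyloxy)phenyl]methyl pentanoate | CCCCC(=O)OCc1ccc(I)c(OC(=O)C(C)C)c1
F6 | step 7 | [4-(3-hydroxyprop-1-en-2-yl)-3-(2-methylpropanoyloxy)phenyl]methyl pentanoate | CCCCC(=O)OCc1ccc(C(=C)CO)c(OC(=O)C(C)C)c1
F7 | step 7 | [4-[(2R)-2-(hydroxymethyl)oxiran-2-yl]-3-(2-methylpropanoyloxy)phenyl]methyl pentanoate | CCCCC(=O)OCc1ccc([C@@]2(CO)CO2)c(OC(=O)C(C)C)c1
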